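Ring A (C1–C5, C10) carries two identical methyl groups (C18, C19) on C4, so it is traced back to achiral 4,4-dimethylcyclohexa-2,5-dienone 2, whose two enone arms are homotopic. One copper-catalysed, ligand-controlled conjugate addition of acetal Grignard reagent 4 to one arm forms C5–C6 and fixes C5. Methylation of the resulting enolate forms C10–C20 and leaves enone 7, in which only C10 can be enolised. Allylation at C10, carbonyl-ene closure of ring B (C8–C9), C8 methylenation, anti-carbomagnesiation of propargyl alcohol, acylation and hydroxycarbonylation then complete the ent-labdane target.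

Key step: step 3

Remarks on the chemistry:
- Labdane numbering (C1–C20) is used for all intermediates.
- The sense of induction of the copper/ferrocenyl diphosphine catalyst on 2 cannot be predicted with certainty. The ligand is defined as whichever enantiomer gives 7 with the configuration shown; both are commercial.
- (R)-2-Methylbutanoic acid is taken as a commercial, enantiopure compound.
- The C8 configuration written for 17–20 is the expected major one; its epimer would converge at ketone 21.

Step 1
Reactants: 1 4,4-dimethylcyclohex-2-en-1-one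
Product: 2 4,4-dimethylcyclohexa-2,5-dien-1-one
Conditions: DDQ (1.3 equiv), 1,4-dioxane, reflux
Reagents that add atoms: none
Why: DDQ dehydrogenation of the enone through its dienol is a standard preparation of 4,4-disubstituted cyclohexadienones, the quaternary C4 ruling out aromatisation, and no stereocentre is formed.

Step 2
Reactants: 3 2-(2-bromoethyl)-1,3-dioxolane
Product: 4 [2-(1,3-dioxolan-2-yl)ethyl]magnesium bromide (solution, titrated and used at once)
Conditions: Mg turnings (I2-activated), 2-MeTHF, 20–25 °C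
Reagents that add atoms: magnesium, [Mg]
Why: Insertion of magnesium into the primary C–Br bond (Grignard formation) should be clean as long as the reagent is made and kept at or below 25 °C, above which acetal-bearing Grignard reagents of this kind decompose.

Step 3
Reactants: 2 4,4-dimethylcyclohexa-2,5-dien-1-one; 4 [2-(1,3-dioxolan-2-yl)ethyl]magnesium bromide; 5 iodomethane
Product: 7 (5S,6S)-5-[2-(1,3-dioxolan-2-yl)ethyl]-4,4,6-trimethylcyclohex-2-en-1-one, via bromomagnesium dienolate 6 (not isolated)
Conditions: CuBr·SMe2 (5 mol %), 1-[2-(diphenylphosphino)ferrocenyl]ethyldicyclohexylphosphine (Josiphos, 6 mol %, the antipode that furnishes (5S,6S)-7), tBuOMe, −78 °C, slow addition of 4 (1.15 equiv); then 5 (5 equiv), DMPU, −78 → 0 °C; aq. NH4Cl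
Reagents that add atoms: none
Why: Transmetallation from 4 gives a chiral monovalent alkylcopper–diphosphine complex that binds one of the two homotopic enone arms of 2; oxidative addition at C5 to a trivalent copper σ-complex and reductive elimination form C5–C6 and release bromomagnesium dienolate 6, which 5 methylates at C10 once DMPU has activated the magnesium enolate. The closest known reaction type is the copper-catalysed enantioselective conjugate addition to 4,4-disubstituted cyclohexa-2,5-dienones with enolate trapping, combined with the CuBr·SMe2/ferrocenyl diphosphine addition of Grignard reagents to cyclic enones. No ring is closed; the six-membered ring of 2 becomes ring A with C1 as carbonyl carbon. C5 is controlled by the ligand, which selects the enone face, whereas C10 is controlled by the substrate, the electrophile approaching the planar C1–C10 enolate anti to the new C5 chain (this centre becomes trigonal again in step 4, so its ratio is not critical). The step needs 1,4- over 1,2-addition, mono-addition and face selection: the soft copper nucleophile secures the first, the second follows because adduct 6 is an enolate and no acceptor until it is alkylated, and the third rests on the ligand, with slow addition at −78 °C keeping the uncatalysed background reaction low.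

Step 4
Reactants: 7 (5S,6S)-5-[2-(1,3-dioxolan-2-yl)ethyl]-4,4,6-trimethylcyclohex-2-en-1-one; 8 allyl bromide (3-bromoprop-1-ene)
Product: 10 (5R,6S)-5-[2-(1,3-dioxolan-2-yl)ethyl]-4,4,6-trimethyl-6-(prop-2-en-1-yl)cyclohex-2-en-1-one, via lithium dienolate 9 (not isolated)
Conditions: LiN(iPr)2 (1.1 equiv), THF, −78 °C; 8 (2 equiv), DMPU, −78 → 0 °C
Reagents that add atoms: none
Why: Deprotonation can only occur at C10 (C2 is vinylic, C4 quaternary) and the cross-conjugated enolate 9 is C-allylated (enolate alkylation) anti to the C5 chain, which together with the axial C4 methyl shields the other face, so that C10 becomes quaternary with C9 trans to C6 and C20 cis to it as in the target.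

Step 5
Reactants: 10 (5R,6S)-5-[2-(1,3-dioxolan-2-yl)ethyl]-4,4,6-trimethyl-6-(prop-2-en-1-yl)cyclohex-2-en-1-one
Product: 11 (5R,6S)-5-[2-(1,3-dioxolan-2-yl)ethyl]-4,4,6-trimethyl-6-[(1E)-prop-1-en-1-yl]cyclohex-2-en-1-one
Conditions: RuHCl(CO)(PPh3)3 (3 mol %), toluene, 90 °C
Reagents that add atoms: none
Why: RuHCl(CO)(PPh3)3-catalysed alkene isomerisation (hydrometallation/β-hydride elimination) should move the terminal double bond one position to the thermodynamically preferred (E)-C9=C11 alkene and cannot go further because C10 is quaternary, and no stereocentre is touched.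

Step 6
Reactants: 11 (5R,6S)-5-[2-(1,3-dioxolan-2-yl)ethyl]-4,4,6-trimethyl-6-[(1E)-prop-1-en-1-yl]cyclohex-2-en-1-one
Product: 13 (2S,3R)-3-[2-(1,3-dioxolan-2-yl)ethyl]-2,4,4-trimethyl-2-[(1E)-prop-1-en-1-yl]cyclohexan-1-one, via lithium enolate 12 (not isolated)
Conditions: Li (2.2 equiv), tBuOH (1 equiv), NH3(l)/THF, −78 °C; then solid NH4Cl
Reagents that add atoms: none
Why: Dissolving-metal (Birch-type) reduction of the enone gives enolate 12, protonated on quench, while the isolated (E)-alkene and the acetal are inert to Li/NH3 at −78 °C, and no stereocentre is formed.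

Step 7
Reactants: 13 (2S,3R)-3-[2-(1,3-dioxolan-2-yl)ethyl]-2,4,4-trimethyl-2-[(1E)-prop-1-en-1-yl]cyclohexan-1-one
Product: 15 2-{2-[(1R,6S)-2,2,6-trimethyl-6-[(1E)-prop-1-en-1-yl]cyclohexyl]ethyl}-1,3-dioxolane, via hydrazone 14 (not isolated)
Conditions: N2H4·H2O (10 equiv), KOH (6 equiv), diethylene glycol, 130 °C; then 200 °C with removal of H2O, argon
Reagents that add atoms: none
Why: Wolff–Kishner reduction (Huang-Minlon procedure) converts the C1 carbonyl through hydrazone 14 into CH2 with loss of N2, a reaction that tolerates one quaternary α-carbon as in 4,4-dimethyl-3-oxo terpenoids, while the acetal and the alkene are base-stable and C10 cannot epimerise.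

Step 8
Reactants: 15 2-{2-[(1R,6S)-2,2,6-trimethyl-6-[(1E)-prop-1-en-1-yl]cyclohexyl]ethyl}-1,3-dioxolane
Product: 16 3-[(1R,6S)-2,2,6-trimethyl-6-[(1E)-prop-1-en-1-yl]cyclohexyl]propanal
Conditions: 1 M HCl, THF, 25 °C
Reagents that add atoms: water, O
Why: Acid-catalysed acetal hydrolysis should release the C8 aldehyde under conditions too mild to protonate the disubstituted alkene, and no stereocentre is affected.

Step 9
Reactants: 16 3-[(1R,6S)-2,2,6-trimethyl-6-[(1E)-prop-1-en-1-yl]cyclohexyl]propanal
Product: 17 (1S,2S,4aR,8aR)-1-ethenyl-5,5,8a-trimethyldecahydronaphthalen-2-ol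
Conditions: Me2AlCl (1.5 equiv), CH2Cl2, −78 → −20 °C; aq. potassium sodium tartrate
Reagents that add atoms: none
Why: In this Me2AlCl-promoted intramolecular carbonyl-ene reaction (ene unit tethered at its olefinic terminus, six-membered closure of ring B) the activated C8 aldehyde bonds to C9 while a C12 hydrogen passes to oxygen through a chair transition state fused trans to ring A with C11 equatorial, so that H9 should come anti to C20 and the C8 hydroxyl equatorial (the C8 centre is removed in step 12).

Step 10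
Reactants: 17 (1S,2S,4aR,8aR)-1-ethenyl-5,5,8a-trimethyldecahydronaphthalen-2-ol
Product: 19 (1S,2S,4aR,8aR)-1-(2-hydroxyethyl)-5,5,8a-trimethyldecahydronaphthalen-2-ol, via B-alkyl-9-BBN adduct 18 (not isolated)
Conditions: 9-BBN (2.5 equiv), THF, 0 → 50 °C; then NaOH, H2O2, 0 → 25 °C
Reagents that add atoms: hydrogen peroxide, OO
Why: Anti-Markovnikov hydroboration of the only alkene gives borane 18 and alkaline H2O2 oxidation replaces boron by hydroxyl at C12, and no stereocentre is formed.

Step 11
Reactants: 19 (1S,2S,4aR,8aR)-1-(2-hydroxyethyl)-5,5,8a-trimethyldecahydronaphthalen-2-ol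
Product: 20 (1S,2S,4aR,8aR)-1-{2-[(tert-butyldimethylsilyl)oxy]ethyl}-5,5,8a-trimethyldecahydronaphthalen-2-ol
Conditions: TBSCl (1.05 equiv), imidazole, CH2Cl2, 0 °C
Reagents that add atoms: tert-butyldimethylsilyl chloride, CC(C)(C)[Si](C)(C)Cl
Why: Silylation is selective for the primary C12 hydroxyl over the hindered secondary C8 hydroxyl and keeps the 1,4-diol from cyclising to a tetrahydrofuran in later steps.

Step 12
Reactants: 20 (1S,2S,4aR,8aR)-1-{2-[(tert-butyldimethylsilyl)oxy]ethyl}-5,5,8a-trimethyldecahydronaphthalen-2-ol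
Product: 21 (1S,4aR,8aR)-1-{2-[(tert-butyldimethylsilyl)oxy]ethyl}-5,5,8a-trimethyloctahydronaphthalen-2(1H)-one
Conditions: Dess–Martin periodinane (1.3 equiv), NaHCO3, CH2Cl2, 0 → 25 °C
Reagents that add atoms: none
Why: Dess–Martin oxidation converts the secondary alcohol into the C8 ketone under buffered conditions that leave the silyl ether intact, and C9 stays in its equatorial, thermodynamically preferred configuration.

Step 13
Reactants: 21 (1S,4aR,8aR)-1-{2-[(tert-butyldimethylsilyl)oxy]ethyl}-5,5,8a-trimethyloctahydronaphthalen-2(1H)-one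
Product: 22 tert-butyl(dimethyl){2-[(1R,4aR,8aR)-5,5,8a-trimethyl-2-methylidenedecahydronaphthalen-1-yl]ethoxy}silane
Conditions: Ph3PCH3Br (3 equiv), KOtBu (2.8 equiv), toluene, 25 → 90 °C
Reagents that add atoms: methyltriphenylphosphonium bromide, C[P+](c1ccccc1)(c1ccccc1)c1ccccc1.[Br-]
Why: Wittig methylenation with Ph3P=CH2 in hot toluene is the usual way to convert hindered 8-oxo decalins into the exocyclic C8=C17 alkene, and any base-mediated equilibration at C9 favours the required equatorial side chain.

Step 14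
Reactants: 22 tert-butyl(dimethyl){2-[(1R,4aR,8aR)-5,5,8a-trimethyl-2-methylidenedecahydronaphthalen-1-yl]ethoxy}silane
Product: 23 (1R,4aR,8aR)-1-(2-bromoethyl)-5,5,8a-trimethyl-2-methylidenedecahydronaphthalene
Conditions: Ph3PBr2 (1.3 equiv), CH2Cl2, 0 → 25 °C
Reagents that add atoms: dibromotriphenylphosphorane, BrP(Br)(c1ccccc1)(c1ccccc1)c1ccccc1
Why: Ph3PBr2 converts primary tert-butyldimethylsilyl ethers directly into bromides (silyl transfer to bromide, then SN2 displacement of the oxyphosphonium group at C12), so deprotection and activation are one operation and the alkene is not touched.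

Step 15
Reactants: 23 (1R,4aR,8aR)-1-(2-bromoethyl)-5,5,8a-trimethyl-2-methylidenedecahydronaphthalene; 24 prop-2-yn-1-ol (propargyl alcohol)
Product: 28 (2Z)-3-iodo-2-{2-[(1R,4aR,8aR)-5,5,8a-trimethyl-2-methylidenedecahydronaphthalen-1-yl]ethyl}prop-2-en-1-ol, via Grignard reagent 25 (not isolated), via chloromagnesium alkoxide 26 (not isolated), via vinylmagnesium chelate 27 (not isolated)
Conditions: 23, Mg, THF, 40 °C; separately 24, iPrMgCl (1.0 equiv), THF, 0 °C; combine, CuI (10 mol %), 25–45 °C; then I2, −40 → 0 °C; aq. NH4Cl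
Reagents that add atoms: iodine, II
Why: In this CuI-catalysed anti-carbomagnesiation of a propargylic magnesium alkoxide the alkyl group of 25 adds to the internal alkyne carbon (C12–C13) and magnesium to the terminal carbon within five-membered chelate 27, so that iodine, introduced with retention, ends cis to CH2OH and the C13=C14 geometry is fixed as (Z).

Step 16
Reactants: 28 (2Z)-3-iodo-2-{2-[(1R,4aR,8aR)-5,5,8a-trimethyl-2-methylidenedecahydronaphthalen-1-yl]ethyl}prop-2-en-1-ol; 29 (2R)-2-methylbutanoic acid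
Product: 30 (2Z)-3-iodo-2-{2-[(1R,4aR,8aR)-5,5,8a-trimethyl-2-methylidenedecahydronaphthalen-1-yl]ethyl}prop-2-en-1-yl (2R)-2-methylbutanoate
Conditions: DCC (1.2 equiv), DMAP (0.1 equiv), CH2Cl2, 0 °C
Reagents that add atoms: none
Why: Steglich esterification acylates the primary allylic alcohol at 0 °C, conditions under which the α-stereocentre of the acid is not expected to racemise and the vinyl iodide is inert.

Step 17
Reactants: 30 (2Z)-3-iodo-2-{2-[(1R,4aR,8aR)-5,5,8a-trimethyl-2-methylidenedecahydronaphthalen-1-yl]ethyl}prop-2-en-1-yl (2R)-2-methylbutanoate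
Product: 31 (2Z)-3-({[(2R)-2-methylbutanoyl]oxy}methyl)-5-[(1R,4aR,8aR)-5,5,8a-trimethyl-2-methylidenedecahydronaphthalen-1-yl]pent-2-enoic acid (target)
Conditions: Pd(OAc)2 (5 mol %), PPh3 (10 mol %), CO (1 atm), KOAc (4 equiv), DMF/H2O (10:1), 25–40 °C; work-up at pH 3–4
Reagents that add atoms: carbon monoxide, [C-]#[O+]; water, O
Why: In this Pd(OAc)2/PPh3-catalysed hydroxycarbonylation the vinyl iodide adds oxidatively to zerovalent palladium, CO inserts and the acyl–palladium bond is cleaved by acetate/water with retention of the C13=C14 geometry, the mild acetate base leaving the 2-methylbutanoate ester and the exocyclic alkene intact.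

Compound list
1 | 4,4-dimethylcyclohex-2-en-1-one | CC1(C)CCC(=O)C=C1 | starting material
2 | 4,4-dimethylcyclohexa-2,5-dien-1-one | CC1(C)C=CC(=O)C=C1 | intermediate
3 | 2-(2-bromoethyl)-1,3-dioxolane | BrCCC1OCCO1 | starting material
4 | [2-(1,3-dioxolan-2-yl)ethyl]magnesium bromide | Br[Mg]CCC1OCCO1 | intermediate
5 | iodomethane | CI | starting material
6 | bromomagnesium 3-[2-(1,3-dioxolan-2-yl)ethyl]-2,4,4-trimethylcyclohexa-1,5-dien-1-olate (C5 configured as in 7, C10 trigonal) | O1CCOC1CC[C@@H]2C(C)(C)C=CC(O[Mg]Br)=C2C | intermediate (not isolated)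
7 | (5S,6S)-5-[2-(1,3-dioxolan-2-yl)ethyl]-4,4,6-trimethylcyclohex-2-en-1-one (chain and methyl trans) | O1CCOC1CC[C@@H]2C(C)(C)C=CC(=O)[C@H]2C | intermediate
8 | allyl bromide (3-bromoprop-1-ene) | C=CCBr | starting material
9 | lithium 3-[2-(1,3-dioxolan-2-yl)ethyl]-2,4,4-trimethylcyclohexa-1,5-dien-1-olate (C5 configured as in 7) | O1CCOC1CC[C@@H]2C(C)(C)C=CC(O[Li])=C2C | intermediate (not isolated)
10 | (5R,6S)-5-[2-(1,3-dioxolan-2-yl)ethyl]-4,4,6-trimethyl-6-(prop-2-en-1-yl)cyclohex-2-en-1-one (allyl trans to the C5 chain) | O1CCOC1CC[C@@H]2C(C)(C)C=CC(=O)[C@@]2(C)CC=C | intermediate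
11 | (5R,6S)-5-[2-(1,3-dioxolan-2-yl)ethyl]-4,4,6-trimethyl-6-[(1E)-prop-1-en-1-yl]cyclohex-2-en-1-one | O1CCOC1CC[C@@H]2C(C)(C)C=CC(=O)[C@@]2(C)/C=C/C | intermediate
12 | lithium (5R,6S)-5-[2-(1,3-dioxolan-2-yl)ethyl]-4,4,6-trimethyl-6-[(1E)-prop-1-en-1-yl]cyclohex-1-en-1-olate | O1CCOC1CC[C@@H]2C(C)(C)CC=C(O[Li])[C@@]2(C)/C=C/C | intermediate (not isolated)
13 | (2S,3R)-3-[2-(1,3-dioxolan-2-yl)ethyl]-2,4,4-trimethyl-2-[(1E)-prop-1-en-1-yl]cyclohexan-1-one | O1CCOC1CC[C@@H]2C(C)(C)CCC(=O)[C@@]2(C)/C=C/C | intermediate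
14 | hydrazone of 13 at C1 | O1CCOC1CC[C@@H]2C(C)(C)CCC(=NN)[C@@]2(C)/C=C/C | intermediate (not isolated)
15 | 2-{2-[(1R,6S)-2,2,6-trimethyl-6-[(1E)-prop-1-en-1-yl]cyclohexyl]ethyl}-1,3-dioxolane | O1CCOC1CC[C@@H]2C(C)(C)CCC[C@@]2(C)/C=C/C | intermediate
16 | 3-[(1R,6S)-2,2,6-trimethyl-6-[(1E)-prop-1-en-1-yl]cyclohexyl]propanal | O=CCC[C@@H]1C(C)(C)CCC[C@@]1(C)/C=C/C | intermediate
17 | (1S,2S,4aR,8aR)-1-ethenyl-5,5,8a-trimethyldecahydronaphthalen-2-ol (trans-decalin, vinyl and hydroxyl equatorial) | O[C@H]1CC[C@@H]2C(C)(C)CCC[C@@]2(C)[C@@H]1C=C | intermediate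
18 | 9-{2-[(1S,2S,4aR,8aR)-2-hydroxy-5,5,8a-trimethyldecahydronaphthalen-1-yl]ethyl}-9-borabicyclo[3.3.1]nonane | O[C@H]1CC[C@@H]2C(C)(C)CCC[C@@]2(C)[C@@H]1CCB3C4CCCC3CCC4 | intermediate (not isolated)
19 | (1S,2S,4aR,8aR)-1-(2-hydroxyethyl)-5,5,8a-trimethyldecahydronaphthalen-2-ol | O[C@H]1CC[C@@H]2C(C)(C)CCC[C@@]2(C)[C@@H]1CCO | intermediate
20 | (1S,2S,4aR,8aR)-1-{2-[(tert-butyldimethylsilyl)oxy]ethyl}-5,5,8a-trimethyldecahydronaphthalen-2-ol | O[C@H]1CC[C@@H]2C(C)(C)CCC[C@@]2(C)[C@@H]1CCO[Si](C)(C)C(C)(C)C | intermediate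
21 | (1S,4aR,8aR)-1-{2-[(tert-butyldimethylsilyl)oxy]ethyl}-5,5,8a-trimethyloctahydronaphthalen-2(1H)-one | O=C1CC[C@@H]2C(C)(C)CCC[C@@]2(C)[C@@H]1CCO[Si](C)(C)C(C)(C)C | intermediate
22 | tert-butyl(dimethyl){2-[(1R,4aR,8aR)-5,5,8a-trimethyl-2-methylidenedecahydronaphthalen-1-yl]ethoxy}silane | C=C1CC[C@@H]2C(C)(C)CCC[C@@]2(C)[C@@H]1CCO[Si](C)(C)C(C)(C)C | intermediate
23 | (1R,4aR,8aR)-1-(2-bromoethyl)-5,5,8a-trimethyl-2-methylidenedecahydronaphthalene | C=C1CC[C@@H]2C(C)(C)CCC[C@@]2(C)[C@@H]1CCBr | intermediate
24 | prop-2-yn-1-ol (propargyl alcohol) | C#CCO | starting material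
25 | {2-[(1R,4aR,8aR)-5,5,8a-trimethyl-2-methylidenedecahydronaphthalen-1-yl]ethyl}magnesium bromide | C=C1CC[C@@H]2C(C)(C)CCC[C@@]2(C)[C@@H]1CC[Mg]Br | intermediate (not isolated)
26 | chloromagnesium prop-2-yn-1-olate | C#CCO[Mg]Cl | intermediate (not isolated)
27 | cyclic (Z)-alkenylmagnesium alkoxide: 2,5-dihydro-1,2-oxamagnesole carrying the 2-[(1R,4aR,8aR)-5,5,8a-trimethyl-2-methylidenedecahydronaphthalen-1-yl]ethyl group on C4 | C=C1CC[C@@H]2C(C)(C)CCC[C@@]2(C)[C@@H]1CCC3=C[Mg]OC3 | intermediate (not isolated)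
28 | (2Z)-3-iodo-2-{2-[(1R,4aR,8aR)-5,5,8a-trimethyl-2-methylidenedecahydronaphthalen-1-yl]ethyl}prop-2-en-1-ol | C=C1CC[C@@H]2C(C)(C)CCC[C@@]2(C)[C@@H]1CC/C(=C/I)CO | intermediate
29 | (2R)-2-methylbutanoic acid | CC[C@@H](C)C(O)=O | starting material
30 | (2Z)-3-iodo-2-{2-[(1R,4aR,8aR)-5,5,8a-trimethyl-2-methylidenedecahydronaphthalen-1-yl]ethyl}prop-2-en-1-yl (2R)-2-methylbutanoate | C=C1CC[C@@H]2C(C)(C)CCC[C@@]2(C)[C@@H]1CC/C(=C/I)COC(=O)[C@H](C)CC | intermediate
31 | (2Z)-3-({[(2R)-2-methylbutanoyl]oxy}methyl)-5-[(1R,4aR,8aR)-5,5,8a-trimethyl-2-methylidenedecahydronaphthalen-1-yl]pent-2-enoic acid | C=C1CC[C@@H]2C(C)(C)CCC[C@@]2(C)[C@@H]1CC/C(=C/C(=O)O)COC(=O)[C@H](C)CC | target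

Total step count: 17
Longest linear sequence: 16 steps (steps 1 and 3–17 from 1; step 2 is a one-step branch that supplies 4)

Steps most likely to fail

1. Step 3. The alkylcopper species may add only slowly at C5 beside the quaternary C4, so that uncatalysed 1,2- or racemic 1,4-addition competes and the enantiomeric purity drops. A second alkyl group may also add to the remaining enone if the enolate is protonated too early. Fallback, setting out from 1 (with 4 and 5) and returning at 7: the C5 centre would be set on the monoenone, which has no second acceptor. Addition of 4 to 1 with the same CuBr·SMe2/ferrocenyl diphosphine catalyst (ligand antipode chosen for the drawn configuration of F1), the cyclohexenone class for which this catalyst type is established, would give the bromomagnesium enolate F1. Methylation in the same flask with 5 and DMPU would give the trans ketone (2S,3S)-3-[2-(1,3-dioxolan-2-yl)ethyl]-2,4,4-trimethylcyclohexan-1-one F2. Kinetic enolisation toward the unhindered C2 (LiN(iPr)2, TMSCl, THF, −78 °C) would give the silyl enol ether F3. Saegusa–Ito oxidation (Pd(OAc)2, MeCN, 25 °C) would then restore the C2=C3 double bond and give 7.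

2. Step 9. The 1,2-disubstituted alkene on the quaternary C10 may be too weak a nucleophile, so that chloride capture at C11 or self-condensation of the aldehyde outruns the hydrogen transfer, or closure may take place on the wrong alkene face. Fallback, setting out from 15 and returning at 17: ring B would be closed by an allylmetal addition instead of an ene reaction. Allylic oxidation of the propenyl methyl group of 15 (SeO2 cat., tBuOOH, CH2Cl2) would give the (E)-allylic alcohol (15 with OH on C12) F4. Acetal hydrolysis (1 M HCl, THF) would give the hydroxy aldehyde F5, and CBr4/PPh3 the allylic bromide F6. Intramolecular Nozaki–Hiyama–Kishi-type allylation with CrCl2 in THF, in which the allylchromium unit attacks C8 through its γ-carbon C9 in a chair transition state, would then give 17.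

3. Step 15. The carbomagnesiation may stall or lose regio- and stereocontrol, and the advanced Grignard reagent may be consumed by protonation or homocoupling. Fallback, setting out from 23 (through 25) and returning at 31, bypassing 28 and 30: the C13–C16 unit would be brought in as a complete ynoate. tert-Butyl propiolate would be lithiated (LiN(iPr)2, THF, −78 °C) and trapped with monomeric formaldehyde to give tert-butyl 4-hydroxybut-2-ynoate F7. Steglich esterification with 29 would give tert-butyl 4-{[(2R)-2-methylbutanoyl]oxy}but-2-ynoate F8. Addition of 25 to F8 in the presence of CuBr·SMe2 (1 equiv) in THF at −78 °C is a syn-carbocupration that places the alkyl group on C13; protonation at −78 °C leaves CH2O and the ester cis and would give the tert-butyl ester of the target F9. TMSOTf/2,6-lutidine in CH2Cl2 followed by aqueous work-up would cleave the tert-butyl ester and give 31.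

Further compounds
F1 | step 3 | bromomagnesium 3-[2-(1,3-dioxolan-2-yl)ethyl]-2,4,4-trimethylcyclohex-1-en-1-olate (ring position 3 configured as C5 of 7) | O1CCOC1CC[C@@H]2C(C)(C)CCC(O[Mg]Br)=C2C
F2 | step 3 | (2S,3S)-3-[2-(1,3-dioxolan-2-yl)ethyl]-2,4,4-trimethylcyclohexan-1-one | O1CCOC1CC[C@@H]2C(C)(C)CCC(=O)[C@H]2C
F3 | step 3 | trimethyl{[(5S,6S)-5-[2-(1,3-dioxolan-2-yl)ethyl]-4,4,6-trimethylcyclohex-1-en-1-yl]oxy}silane | O1CCOC1CC[C@@H]2C(C)(C)CC=C(O[Si](C)(C)C)[C@H]2C
F4 | step 9 | (E)-allylic alcohol: 15 with a hydroxyl group on the terminal propenyl carbon (C12) | O1CCOC1CC[C@@H]2C(C)(C)CCC[C@@]2(C)/C=C/CO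
F5 | step 9 | hydroxy aldehyde: 16 with a hydroxyl group on C12 | O=CCC[C@@H]1C(C)(C)CCC[C@@]1(C)/C=C/CO
F6 | step 9 | allylic bromide: 16 with bromine on C12 | O=CCC[C@@H]1C(C)(C)CCC[C@@]1(C)/C=C/CBr
F7 | step 15 | tert-butyl 4-hydroxybut-2-ynoate | OCC#CC(=O)OC(C)(C)C
F8 | step 15 | tert-butyl 4-{[(2R)-2-methylbutanoyl]oxy}but-2-ynoate | CC[C@@H](C)C(=O)OCC#CC(=O)OC(C)(C)C
F9 | step 15 | tert-butyl ester of 31 | C=C1CC[C@@H]2C(C)(C)CCC[C@@]2(C)[C@@H]1CC/C(=C/C(=O)OC(C)(C)C)COC(=O)[C@H](C)CC
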